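**Retrosynthetic overview**
1. Target ⇒ phenol acetate removal, tigloylation of O10 and 4-acetoxybenzoylation of O6; the C6 carbinol comes from a hydroxyl-directed reduction of a C6 ketone, the C4 isopropyl carbinol from organocerium addition to a C4 ketone.
2. Feature the plan rests on: the seven-membered ring C1–C10–C9–C8–C7–C6–C5 holds the C8=C9 alkene and, with O6 written as an enol ether, a C5=C6 alkene, with sp3 C7 between them. This cyclohepta-1,4-diene is the product pattern of a cis-divinylcyclopropane Cope rearrangement whose new σ bond is C1–C10 (quaternary C1, oxygenated C10).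
3. Key disconnection: C7–C8 and C1–C10, giving a 2-silyloxydiene on the ethylene ketal of 3-methylcyclopent-2-enone (C1–C7, C15) and an (E)-4-silyloxy vinyldiazoacetate (C8–C10, ester carbon = C14), joined by enantioselective rhodium-carbenoid cyclopropanation of C6=C7 followed by Cope rearrangement.
4. Ring order: the five-membered ring comes with the starting enone; the transient cyclopropane C6–C7–C8 and then the seven-membered ring form in one step. Stereocentres follow in the order C1/C10 (key step), C5 (cis ring fusion), C4 (convex-face addition), C6 (directed reduction).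

Key step: step 8

Numbering used throughout: C1 = quaternary fusion carbon (methyl C15); C2, C3 = ring CH2; C4 = isopropyl carbinol carbon; C5 = fusion CH; C6 = aroyloxy carbon; C7 = CH2; C8 = alkene carbon bearing C14; C9 = alkene CH; C10 = tigloyloxy carbon. TBS = t-BuMe2Si, TES = Et3Si. The target is (1R,4R,5S,6S,10S): cis-fused, with C15, H5, O6 and isopropyl on one face and O4 and O10 on the other.

Assumption: Rh2(R-DOSP)4, dirhodium tetrakis[(R)-N-(4-dodecylbenzenesulfonyl)prolinate], is taken to select the same carbenoid face as with simple vinyl- and aryldiazoacetates (styrene gives the (1S,2R)-cyclopropane with the latter), which maps onto (1R,10S)-17; should the sense prove opposite, the commercially available Rh2(S-DOSP)4 is used.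

**Step 1**
Reactants: 1 3-methylcyclopent-2-en-1-one
Product: 3 2-bromo-3-methylcyclopent-2-en-1-one, via dibromide 2 (not isolated)
Conditions: Br2, CH2Cl2, 0 °C; then Et3N, 0 °C → rt
Reagents that add atoms: bromine, BrBr
Why: Bromine adds across the enone alkene and triethylamine removes HBr from the α-carbon of the dibromide, the standard addition–elimination α-bromination of a cyclic enone.

**Step 2**
Reactants: 3 2-bromo-3-methylcyclopent-2-en-1-one
Product: 4 6-bromo-7-methyl-1,4-dioxaspiro[4.4]non-6-ene
Conditions: HOCH2CH2OH, p-TsOH (cat.), benzene, reflux with azeotropic removal of water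
Reagents that add atoms: ethane-1,2-diol, OCCO
Why: Acid-catalysed ketalisation; the vinylic bromine holds the alkene in place, as is known for dioxolanes of 2-bromocycloalkenones.

**Step 3**
Reactants: 4 6-bromo-7-methyl-1,4-dioxaspiro[4.4]non-6-ene
Product: 7 1-(7-methyl-1,4-dioxaspiro[4.4]non-6-en-6-yl)ethan-1-one, via vinyllithium 5 (not isolated), via lithium hemiaminal alkoxide 6 (not isolated)
Conditions: n-BuLi, THF, −78 °C; MeC(O)N(OMe)Me, −78 → 0 °C; then H2O
Reagents that add atoms: n-butyllithium, [Li]CCCC (lithium held only in 5 and 6); N-methoxy-N-methylacetamide, CON(C)C(C)=O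
Why: Bromine–lithium exchange gives the vinyllithium, and its addition to the N-methoxy-N-methylamide stops at the chelated tetrahedral adduct, so work-up should release the methyl ketone without over-addition (organolithium acylation).

**Step 4**
Reactants: 7 1-(7-methyl-1,4-dioxaspiro[4.4]non-6-en-6-yl)ethan-1-one
Product: 9 silyloxydiene triethyl{[1-(7-methyl-1,4-dioxaspiro[4.4]non-6-en-6-yl)ethenyl]oxy}silane, via lithium enolate 8 (not isolated)
Conditions: LiN(i-Pr)2, THF, −78 °C; Et3SiCl, −78 → 0 °C; non-aqueous work-up
Reagents that add atoms: lithium diisopropylamide, [Li]N(C(C)C)C(C)C (lithium held only in 8); chlorotriethylsilane, CC[Si](Cl)(CC)CC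
Why: Kinetic deprotonation of the enone at the α'-methyl group gives the cross-conjugated enolate, whose O-silylation furnishes the 2-silyloxydiene (kinetic silyl enol ether formation).

**Step 5**
Reactants: 10 glycine methyl ester hydrochloride
Product: 11 methyl diazoacetate
Conditions: NaNO2, H2SO4 (cat.), CH2Cl2/H2O, −5 °C; kept and used as a CH2Cl2 solution
Reagents that add atoms: sodium nitrite, [Na+].[O-]N=O
Why: Diazotisation of the α-amino ester, the ester-stabilised diazonium ion losing a proton to give the diazoacetate.

**Step 6**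
Reactants: 11 methyl diazoacetate; 12 (tert-butyldimethylsilyloxy)acetaldehyde
Product: 13 methyl 4-(tert-butyldimethylsilyloxy)-2-diazo-3-hydroxybutanoate (racemic)
Conditions: DBU (10 mol%), MeCN, 0 °C → rt
Reagents that add atoms: none
Why: Base-catalysed aldol-type addition of the diazoacetate carbon to the aldehyde; the racemic carbinol centre is removed in step 7.

**Step 7**
Reactants: 13 methyl 4-(tert-butyldimethylsilyloxy)-2-diazo-3-hydroxybutanoate
Product: 15 methyl (E)-4-(tert-butyldimethylsilyloxy)-2-diazobut-3-enoate, via dichlorophosphate 14 (not isolated)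
Conditions: POCl3, Et3N, CH2Cl2, 0 °C; used promptly
Reagents that add atoms: phosphoryl chloride, O=P(Cl)(Cl)Cl (atoms held only in 14)
Why: Phosphorylation of the hydroxyl and amine-induced anti elimination (dehydration of a β-hydroxy-α-diazo ester to a vinyldiazoacetate); the (E)-enol ether is expected because the silyloxy group lies anti to the diazo ester in the eliminating conformer, so the geometry is fixed by the elimination and not by an aldehyde enolisation.

**Step 8 (key step)**
Reactants: 9 silyloxydiene; 15 methyl (E)-4-(tert-butyldimethylsilyloxy)-2-diazobut-3-enoate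
Product: 17 cycloheptadiene ester (1R,10S; C8 CO2Me on C8=C9; C10 OTBS; C1 methyl; C5=C6 with C6 OTES; C4 ethylene ketal), via divinylcyclopropane 16 (not isolated)
Conditions: Rh2(R-DOSP)4 (1 mol%), 2,2-dimethylbutane, −45 °C → rt, 15 (1.5 equiv) added over 2 h; then toluene, 90 °C
Reagents that add atoms: none
Why: The divalent rhodium carboxylate Rh2(R-DOSP)4 decomposes 15 to a donor–acceptor vinylcarbenoid, which transfers C8 to the terminal, most nucleophilic alkene of 9 in a concerted asynchronous (2+1) addition (C7 bonds first, the charge at C6 being stabilised by the silyloxy group) and so closes the three-membered ring C6–C7–C8 of cis-divinylcyclopropane 16; on warming, 16 undergoes a Cope rearrangement through a boat transition state with both alkenyl groups folded over the ring, which breaks C6–C8, joins C1 to C10 and thereby closes the seven-membered ring by a [3,3]-sigmatropic shift. The closest known reaction type is the tandem cyclopropanation–Cope rearrangement (formal (4+3) cycloaddition) of rhodium vinylcarbenoids with 2-silyloxydienes and with cyclic dienes that carry a methyl-bearing, fully substituted terminus; the (E)-4-silyloxy group on the carbenoid is the untested element. The cyclopropane configuration (1R,2S), set by the chiral catalyst, is relayed by the boat geometry: the (E)-silyloxy group on C10 and ring carbon C2 on C1 point outward and end cis, so O10 should come out trans to the inward C1 methyl and the two new stereocentres as 1R,10S. The step needs site selectivity for the enol-ether alkene over the tetrasubstituted alkene (secured by electron density and sterics), reaction at the carbenoid carbon and not at the vinyl terminus (favoured by the substituted terminus, the methyl ester and the hydrocarbon solvent), a cis arrangement of the two alkenyl groups (favoured by donor–acceptor carbenoids, and reachable from a trans isomer by thermal opening and reclosure of the donor–acceptor cyclopropane) and catalyst-controlled facial selectivity. The inward methyl at C1 slows the rearrangement, which is why the mixture is heated.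

**Step 9**
Reactants: 17 cycloheptadiene ester
Product: 18 allylic alcohol (1R,10S; C8 CH2OH; otherwise as 17)
Conditions: i-Bu2AlH (2.5 equiv), CH2Cl2, −78 °C; aqueous potassium sodium tartrate work-up
Reagents that add atoms: none
Why: 1,2-Reduction of the conjugated ester to the primary allylic alcohol by the aluminium hydride at low temperature, which the silyl ether, the silyl enol ether and the ketal tolerate.

**Step 10**
Reactants: 18 allylic alcohol
Product: 20 C14-methyl diene (1R,10S; C8 CH3 on C8=C9; C10 OTBS; C6 OTES enol ether; C4 ketal), via allylic mesylate 19 (not isolated)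
Conditions: MeSO2Cl, Et3N, CH2Cl2, −30 °C; then LiEt3BH, THF, 0 °C
Reagents that add atoms: methanesulfonyl chloride, CS(Cl)(=O)=O (atoms held only in 19)
Why: The primary allylic sulfonate is displaced by hydride in an SN2 reaction at the unhindered CH2 (the SN2' position C9 is shielded by C10 and its silyl ether), so C8=C9 should stay in place (deoxygenation by sulfonate reduction).

**Step 11**
Reactants: 20 C14-methyl diene
Product: 22 C6 alcohol (1R,5S,6R,10S; cis-fused; C4 ketal; C10 OTBS), via ketone 21 (not isolated)
Conditions: Bu4NF, AcOH, THF, −20 → 0 °C; then MeOH, NaBH4, 0 °C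
Reagents that add atoms: none
Why: Buffered fluoride cleaves only the triethylsilyl enol ether, and the enol is protonated at C5 without moving the β,γ-alkene into conjugation, the cis-fused ketone being the expected kinetic (convex-face) and thermodynamic isomer; borohydride reduction of the ketone from the convex face should then give the 6R alcohol, whose configuration is erased in step 14 and therefore does not matter.

**Step 12**
Reactants: 22 C6 alcohol
Product: 23 C4 ketone (1R,5S,6R,10S; cis-fused β-hydroxy cyclopentanone; C10 OTBS)
Conditions: pyridinium p-toluenesulfonate (cat.), acetone/H2O 10:1, 50 °C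
Reagents that add atoms: water, O
Why: Mild acid-catalysed ketal hydrolysis frees the C4 ketone while the hindered secondary TBS ether survives; under these enolising conditions C5 can settle in the cis-fused arrangement, expected to be the more stable one for this angularly methylated hydroazulenone, so a trans-fused share from step 11 would converge here.

**Step 13**
Reactants: 23 C4 ketone
Product: 24 diol (1R,4R,5S,6R,10S; C4 OH and isopropyl; C6 OH; C10 OTBS)
Conditions: i-PrMgCl (4 equiv), CeCl3 (anhydrous, 4 equiv), THF, −78 → 0 °C
Reagents that add atoms: isopropylmagnesium chloride, CC(C)[Mg]Cl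
Why: Organocerium 1,2-addition to the hindered, enolisable cyclopentanone (one equivalent is spent on the C6 hydroxyl); attack is expected on the convex face, anti to the C5–C6 bond, which puts isopropyl cis to H5 and the new hydroxyl on the concave face (4R).

**Step 14**
Reactants: 24 diol
Product: 25 β-hydroxy ketone (1R,4R,5R,10S; C6 ketone; C4 tertiary OH; the C5 descriptor changes by priority only)
Conditions: Dess–Martin periodinane (1.5 equiv), NaHCO3, CH2Cl2, 0 °C → rt
Reagents that add atoms: none
Why: Dess–Martin oxidation converts only the secondary C6 alcohol into the ketone under buffered, non-enolising conditions, leaving the tertiary aldol, the β,γ-alkene and C5 untouched.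

**Step 15**
Reactants: 25 β-hydroxy ketone
Product: 26 anti-diol (1R,4R,5S,6S,10S; C6 OH on the convex face; C10 OTBS)
Conditions: Me4NBH(OAc)3 (5 equiv), MeCN/AcOH 1:1, −30 °C
Reagents that add atoms: none
Why: Evans–Saksena reduction: the C4 hydroxyl exchanges onto boron and delivers hydride intramolecularly to the concave face of the C6 carbonyl, which should give the 1,3-anti diol with the C6 hydroxyl cis to H5 (6S).

**Step 16**
Reactants: 27 4-acetoxybenzoic acid
Product: 28 4-acetoxybenzoyl chloride
Conditions: (COCl)2, DMF (cat.), CH2Cl2, 0 °C → rt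
Reagents that add atoms: oxalyl chloride, O=C(Cl)C(Cl)=O
Why: Acid chloride formation through the chloroiminium species generated from DMF; the aryl acetate is inert.

**Step 17**
Reactants: 26 anti-diol; 28 4-acetoxybenzoyl chloride
Product: 29 C6 4-acetoxybenzoate (1R,4R,5S,6S,10S; C10 OTBS; C4 OH free)
Conditions: pyridine, DMAP (cat.), CH2Cl2, 0 °C → rt
Reagents that add atoms: none
Why: Nucleophile-catalysed acylation of the secondary C6 hydroxyl with retention; the tertiary C4 hydroxyl is too hindered to compete.

**Step 18**
Reactants: 29 C6 4-acetoxybenzoate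
Product: 30 C10 alcohol (1R,4R,5S,6S,10S)
Conditions: HF·pyridine, pyridine/THF, 0 °C → rt
Reagents that add atoms: none
Why: Fluoride-mediated desilylation under weakly acidic conditions, to which the aryl acetate, the benzoate-type ester and the tertiary alcohol are stable.

**Step 19**
Reactants: 30 C10 alcohol; 31 tiglic acid
Product: 32 C10 tiglate C6 4-acetoxybenzoate (1R,4R,5S,6S,10S)
Conditions: 31, 2,4,6-Cl3C6H2COCl, Et3N, toluene, rt; then 30, DMAP, toluene, rt → 50 °C
Reagents that add atoms: none
Why: Yamaguchi esterification: DMAP attacks the mixed anhydride at the tigloyl carbonyl and the acylpyridinium acylates the hindered allylic C10 hydroxyl with retention, the (E)-alkene of the tiglate being configurationally stable.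

**Step 20**
Reactants: 32 C10 tiglate C6 4-acetoxybenzoate
Product: 33 target CNP0273650.3
Conditions: NH4OAc, MeOH/H2O 4:1, rt
Reagents that add atoms: none
Why: Chemoselective methanolysis of the activated aryl acetate, which should be cleaved far faster than the two alkyl esters, releases the phenol.

**Compound list**
1 | 3-methylcyclopent-2-en-1-one | CC1=CC(=O)CC1 | starting material
2 | 2,3-dibromo-3-methylcyclopentan-1-one (racemic adduct) | CC1(Br)CCC(=O)C1Br | intermediate
3 | 2-bromo-3-methylcyclopent-2-en-1-one | CC1=C(Br)C(=O)CC1 | intermediate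
4 | 6-bromo-7-methyl-1,4-dioxaspiro[4.4]non-6-ene | CC1=C(Br)C2(CC1)OCCO2 | intermediate
5 | (7-methyl-1,4-dioxaspiro[4.4]non-6-en-6-yl)lithium | [Li]C1=C(C)CCC12OCCO2 | intermediate
6 | lithium 1-[methoxy(methyl)amino]-1-(7-methyl-1,4-dioxaspiro[4.4]non-6-en-6-yl)ethan-1-olate | CON(C)C(C)(O[Li])C1=C(C)CCC12OCCO2 | intermediate
7 | 1-(7-methyl-1,4-dioxaspiro[4.4]non-6-en-6-yl)ethan-1-one | CC(=O)C1=C(C)CCC12OCCO2 | intermediate
8 | lithium 1-(7-methyl-1,4-dioxaspiro[4.4]non-6-en-6-yl)ethen-1-olate | [Li]OC(=C)C1=C(C)CCC12OCCO2 | intermediate
9 | triethyl{[1-(7-methyl-1,4-dioxaspiro[4.4]non-6-en-6-yl)ethenyl]oxy}silane | C=C(O[Si](CC)(CC)CC)C1=C(C)CCC12OCCO2 | intermediate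
10 | glycine methyl ester hydrochloride | COC(=O)C[NH3+].[Cl-] | starting material
11 | methyl diazoacetate | COC(=O)C=[N+]=[N-] | intermediate
12 | (tert-butyldimethylsilyloxy)acetaldehyde | CC(C)(C)[Si](C)(C)OCC=O | starting material
13 | methyl 4-(tert-butyldimethylsilyloxy)-2-diazo-3-hydroxybutanoate (racemic) | COC(=O)C(=[N+]=[N-])C(O)CO[Si](C)(C)C(C)(C)C | intermediate
14 | methyl 4-(tert-butyldimethylsilyloxy)-2-diazo-3-(dichlorophosphoryloxy)butanoate | COC(=O)C(=[N+]=[N-])C(OP(=O)(Cl)Cl)CO[Si](C)(C)C(C)(C)C | intermediate
15 | methyl (E)-4-(tert-butyldimethylsilyloxy)-2-diazobut-3-enoate | COC(=O)C(=[N+]=[N-])/C=C/O[Si](C)(C)C(C)(C)C | intermediate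
16 | methyl (1R,2S)-1-[(E)-2-(tert-butyldimethylsilyloxy)ethenyl]-2-(7-methyl-1,4-dioxaspiro[4.4]non-6-en-6-yl)-2-(triethylsilyloxy)cyclopropane-1-carboxylate | COC(=O)[C@@]1(/C=C/O[Si](C)(C)C(C)(C)C)C[C@]1(O[Si](CC)(CC)CC)C2=C(C)CCC23OCCO3 | intermediate
17 | (1R,10S)-cycloheptadiene ester: C8 CO2Me, C8=C9, C10 OTBS, C1 CH3, C5=C6 with C6 OTES, C4 ethylene ketal | CC(C)(C)[Si](C)(C)O[C@H]1C=C(C(=O)OC)CC(O[Si](CC)(CC)CC)=C2[C@@]1(C)CCC23OCCO3 | intermediate
18 | (1R,10S)-allylic alcohol: C8 CH2OH, otherwise as 17 | CC(C)(C)[Si](C)(C)O[C@H]1C=C(CO)CC(O[Si](CC)(CC)CC)=C2[C@@]1(C)CCC23OCCO3 | intermediate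
19 | (1R,10S)-allylic mesylate: C8 CH2OSO2Me, otherwise as 17 | CC(C)(C)[Si](C)(C)O[C@H]1C=C(COS(C)(=O)=O)CC(O[Si](CC)(CC)CC)=C2[C@@]1(C)CCC23OCCO3 | intermediate
20 | (1R,10S)-C14-methyl diene: C8 CH3, C8=C9, C10 OTBS, C6 OTES enol ether, C4 ketal | CC(C)(C)[Si](C)(C)O[C@H]1C=C(C)CC(O[Si](CC)(CC)CC)=C2[C@@]1(C)CCC23OCCO3 | intermediate
21 | (1R,5S,10S)-cis-fused C6 ketone, C4 ketal, C10 OTBS | CC(C)(C)[Si](C)(C)O[C@H]1C=C(C)CC(=O)[C@@H]2[C@@]1(C)CCC23OCCO3 | intermediate
22 | (1R,5S,6R,10S)-C6 alcohol, C4 ketal, C10 OTBS | CC(C)(C)[Si](C)(C)O[C@H]1C=C(C)C[C@@H](O)[C@@H]2[C@@]1(C)CCC23OCCO3 | intermediate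
23 | (1R,5S,6R,10S)-C4 ketone with C6 OH, C10 OTBS | CC(C)(C)[Si](C)(C)O[C@H]1C=C(C)C[C@@H](O)[C@@H]2[C@@]1(C)CCC2=O | intermediate
24 | (1R,4R,5S,6R,10S)-diol: C4 OH and isopropyl, C6 OH, C10 OTBS | CC(C)(C)[Si](C)(C)O[C@H]1C=C(C)C[C@@H](O)[C@@H]2[C@@]1(C)CC[C@@]2(O)C(C)C | intermediate
25 | (1R,4R,5R,10S)-β-hydroxy ketone: C6 ketone, C4 OH and isopropyl, C10 OTBS | CC(C)(C)[Si](C)(C)O[C@H]1C=C(C)CC(=O)[C@@H]2[C@@]1(C)CC[C@@]2(O)C(C)C | intermediate
26 | (1R,4R,5S,6S,10S)-anti-diol: C6 OH cis to H5, C4 OH, C10 OTBS | CC(C)(C)[Si](C)(C)O[C@H]1C=C(C)C[C@H](O)[C@@H]2[C@@]1(C)CC[C@@]2(O)C(C)C | intermediate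
27 | 4-acetoxybenzoic acid | CC(=O)Oc1ccc(cc1)C(O)=O | starting material
28 | 4-acetoxybenzoyl chloride | CC(=O)Oc1ccc(cc1)C(Cl)=O | intermediate
29 | (1R,4R,5S,6S,10S)-C6 4-acetoxybenzoate, C10 OTBS, C4 OH | CC(C)(C)[Si](C)(C)O[C@H]1C=C(C)C[C@H](OC(=O)c2ccc(OC(C)=O)cc2)[C@@H]3[C@@]1(C)CC[C@@]3(O)C(C)C | intermediate
30 | (1R,4R,5S,6S,10S)-C10 alcohol, C6 4-acetoxybenzoate, C4 OH | O[C@H]1C=C(C)C[C@H](OC(=O)c2ccc(OC(C)=O)cc2)[C@@H]3[C@@]1(C)CC[C@@]3(O)C(C)C | intermediate
31 | tiglic acid, (E)-2-methylbut-2-enoic acid | C/C=C(\C)C(O)=O | starting material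
32 | (1R,4R,5S,6S,10S)-C10 tiglate, C6 4-acetoxybenzoate, C4 OH | C/C=C(\C)C(=O)O[C@H]1C=C(C)C[C@H](OC(=O)c2ccc(OC(C)=O)cc2)[C@@H]3[C@@]1(C)CC[C@@]3(O)C(C)C | intermediate
33 | CNP0273650.3, (1R,4R,5S,6S,10S)-C10 tiglate C6 4-hydroxybenzoate | C/C=C(\C)C(=O)O[C@H]1C=C(C)C[C@H](OC(=O)c2ccc(O)cc2)[C@@H]2[C@@]1(C)CC[C@@]2(O)C(C)C | target

**Step count**
Total: 20 steps. Longest linear sequence: 16 steps (steps 1–4, 8–15, 17–20, from 3-methylcyclopent-2-en-1-one).

**Steps most likely to fail**

Step 8 (cyclopropanation–Cope union). What may go wrong: enantiofacial discrimination at the hindered 1,1-disubstituted enol ether may be poor, and material passing through the trans-cyclopropane and its ring-opened zwitterion would lose its configuration, so 17 could form with low enantiomeric purity. Reaction at the silyloxy-bearing vinyl terminus would appear as open-chain by-products and is countered by the hydrocarbon solvent and slow addition. Fallback: classical resolution in place of catalyst control. It sets out from diol 26 of insufficient enantiomeric purity (made by the same steps, if need be with achiral Rh2(O2CC7H15)4 in step 8). Esterification of the C6 hydroxyl with (S)-2-methoxy-2-phenylacetic acid (N,N'-dicyclohexylcarbodiimide, DMAP, CH2Cl2, −10 °C) should give two diastereomeric esters, from which the (1R,4R,5S,6S,10S) (S)-O-methylmandelate ester F1 is separated by chromatography or crystallisation. Methanolysis (K2CO3, MeOH) returns to the route at enantiomerically pure 26.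

Step 13 (isopropyl addition). What may go wrong: the secondary organometallic may act as a base or hydride donor toward the hindered ketone (enolisation, β-hydride reduction), or the metal aldolate may open by retro-aldol cleavage, so that little adduct forms. Fallback: a smaller sp2 nucleophile that cannot transfer hydride, followed by selective hydrogenation. It sets out from 23: CH2=C(CH3)MgBr with CeCl3 in THF at −78 °C should add from the convex face to give the isopropenyl carbinol F2. Hydrogenation of its 1,1-disubstituted alkene with H2 and RhCl(PPh3)3 in benzene, which should leave the hindered trisubstituted C8=C9 alkene untouched, returns to the route at 24.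

Step 15 (directed reduction). What may go wrong: slow exchange of the tertiary C4 hydroxyl onto boron may let hydride arrive undirected (poor facial selectivity at C6) or not at all, and the tertiary aldol 25 may suffer retro-aldol cleavage or dehydration on the way. Fallback: inversion in place of the oxidation–reduction pair. It sets out from diol 24 (6R alcohol): a Mitsunobu reaction with 4-acetoxybenzoic acid 27 (PPh3, diisopropyl azodicarboxylate, toluene, 0 °C → rt), in which the carboxylate enters from the convex face with inversion at C6, should give 29 directly and so comes back to the route at 29. Steps 14 to 17 are then not needed; the concave C4 hydroxyl cannot reach the backside of C6, so oxetane formation is not expected.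

**Further compounds**
F1 | step 8 | (1R,4R,5S,6S,10S)-C6 (S)-2-methoxy-2-phenylacetate of diol 26 | CC(C)(C)[Si](C)(C)O[C@H]1C=C(C)C[C@H](OC(=O)[C@@H](OC)c2ccccc2)[C@@H]3[C@@]1(C)CC[C@@]3(O)C(C)C
F2 | step 13 | (1R,4S,5S,6R,10S)-isopropenyl carbinol: C4 OH and prop-1-en-2-yl (on the face of H5), C6 OH, C10 OTBS | CC(C)(C)[Si](C)(C)O[C@H]1C=C(C)C[C@@H](O)[C@@H]2[C@@]1(C)CC[C@@]2(O)C(C)=C
F0 | step 15 | none | none
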